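## The problem

Target 12 is a diarylmethane in which two acetylated phloroglucinol monomethyl ethers share one methylene carbon. It has no stereocentre, so the whole task is one of position, not of configuration. Ring B (C1′ bridge, C2′ OH, C3′ CH3, C4′ OH, C5′ acetyl, C6′ OCH3) carries five different substituents on six carbons. Which of its three oxygens is methylated, and where the C‑methyl sits relative to the bridge, cannot be settled reliably by selective substitution of a preformed methylphloroglucinol. Ring A (C1 bridge, C2 and C6 OH, C3 acetyl, C4 OCH3, C5 H) is symmetric until it is acetylated and can therefore come from a symmetric phenol. The bridge must be made as an unsymmetrical junction, because condensing two different acylphloroglucinols with a one‑carbon electrophile gives homo‑ and hetero‑dimers together. The free polyphenols are air‑sensitive, the methylene bridge between two such rings can be cleaved or scrambled by strong acid and, once the rings carry acyl groups, by base, and the acetyl groups are enolisable; the acetyl groups should therefore arrive last and under mild conditions. The enabling feature is that C4′, C5′ and C6′ with its methoxy group are a latent (E)‑3‑methoxy‑2‑enoate (C4′ ester carbon, C5′ alpha CH, C6′ enol ether carbon) with C1′ as its gamma carbon, while C2′, C3′ and the C‑methyl are a propanoyl unit. Ring B can thus be closed by forming C1′–C2′ and C3′–C4′.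

## Retrosynthesis

**12 to 11.** The two aryl–acetyl bonds (C5′–acetyl in ring B, C3–acetyl in ring A) are cut first. C5′ is the only unsubstituted carbon of ring B and the two open carbons of ring A are equivalent, so tetraphenol 11 can give only one constitution per ring. Carrying the acetyl groups earlier would put enolisable ketones into every strong‑base step and would make the bridge base‑labile. The forward reaction must stop at one acyl group per ring; a nitrile‑based Hoesch acylation does so because the ketiminium group deactivates the ring that bears it.

**11 to 10.** Only ring A needs protection, since the two ring B hydroxyls are formed free in the ring construction. Methoxymethyl ethers are chosen for three reasons: they direct the lithiation that introduces the bridge carbon, they survive amide bases, methoxide and hydrogenation, and they are removed by dilute acid in an alcohol. Removing them in a separate step before the acylation keeps electrophilic alkoxymethyl species away from the Lewis‑acidic conditions of the last step.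

**10 to 7 and 8.** Ring B is opened at C1′–C2′ and C3′–C4′. This gives the (E)‑3‑methoxy‑2‑enoate 7, whose gamma carbon already carries the ring A benzyl group, and the propanoyl donor 8. The neighbouring cut, bridge carbon to C1′ by Friedel–Crafts benzylation of a finished ring B, leaves the substitution pattern of ring B to be found elsewhere and is kept only as a reserve. Building ring A by annulation instead would spend the key step on the ring that is easy to buy. With the chosen cut the methoxy group, the C‑methyl and the bridge take their places by connectivity alone, and the precursor is acyclic apart from one symmetric arene. The forward reaction has to acylate the dienolate of 7 at its gamma carbon and then close through carbon, not oxygen. The propanoyl unit is delivered as the N‑methoxy‑N‑methylamide 8 and not as a simple alkyl ester. An ester would release the acidic keto ester 9 while dienolate is still present and would itself be enolised by any excess amide base, whereas the chelated adduct of 8 keeps the ketone masked until the cyclisation medium is added.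

**7 to 6, and 6 to 3 and 5.** The bond between the future bridge carbon and the future C1′ is cut as an alkene: hydrogenation of dienoate 6, which comes from aldehyde 3 and phosphonate 5 by Horner–Wadsworth–Emmons olefination. The obvious neighbour is alkylation of a 3‑methoxybutenoate dienolate with the ring A benzylic halide. That halide has two ortho and one para oxygen donors, ionises readily and attacks its own ring, and the alkylation would also raise an alpha‑versus‑gamma question. Aldehyde 3 is stable, the olefination is regiochemically fixed, and the enol ether geometry is brought in with the reagent. The forward sequence asks only that the styrenyl double bond be reduced and the push–pull enol ether double bond be left.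

**5 to 4.** The C–P bond is cut back to the commercial (E)‑bromide 4 (Michaelis–Arbuzov reaction).

**3 to 2, and 2 to 1.** The formyl carbon is removed from the position between the two acetal oxygens (directed ortho‑metalation of 2 and formylation), and the two acetal groups are removed to reach commercial 5‑methoxyresorcinol 1.

## Roads not taken

**Alternative 1:** The cut is made in ring B at the C4′–O bond and the C5′–acetyl bond together, with no ring formed. The precursor is the ortho‑silyl aryl triflate A1 of a tri‑O‑benzyl diarylmethane. Fluoride would unmask the strained triple bond between C4′ and C5′, and acetic acid A2 would add across it, oxygen to C4′ and acyl to C5′, to give hydroxy ketone A3.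
- Merits: ring B gets its acetyl group under nearly neutral conditions, with no electrophilic acylation of the acid‑sensitive diarylmethane. The methoxy group at C6′ polarises the triple bond so that oxygen should go to the remote carbon C4′, which is the required sense.
- Weak points: A1 is a ring B with six different substituents, so the regiochemical problem of ring B is enlarged, not solved. It would need a long halogenation, silyl‑transfer and triflation sequence on a late intermediate. The triple bond is flanked on both sides, and protonation of the aryl anion before acyl transfer would give only an aryl ester. Ring A would still need a separate acylation, followed by hydrogenolysis of three benzyl ethers.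
- Comparison: this road is better in one respect, since ring B is never acylated late. The chosen plan sets against this that C5′ is the only open carbon of ring B in 11, so position is not in doubt there, and that it constructs ring B from 7 and 8 instead of presupposing it, in far fewer steps.

**Alternative 2:** Ring A is cut at C5–C4 (CH carbon to methoxy carbon) and C2–C3 (hydroxyl carbon to acetyl carbon). The 1‑methoxy‑1,3‑bis(trimethylsilyloxy)diene A4, which carries the ring B benzyl group on its central carbon, would add through its terminus to the methoxy‑bearing carbon of 4‑methoxybut‑3‑yn‑2‑one A5. Closure onto the ester with expulsion of its alkoxide would aromatise ring A to A6.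
- Merits: ring A arrives with its methoxy and acetyl groups in place, positioned by the polarity of the two partners. Only ring B then needs an acetyl group, so the question of over‑acylating ring A never arises.
- Weak points: A5 is a sensitive push–pull alkyne and not a shelf reagent. A4 must already contain the complete, correctly differentiated ring B (two benzyl ethers, one methyl ether, one C‑methyl), so the hard ring is again presupposed, and its bulk sits on the reacting diene. Cycloaromatisations of such dienes with alkoxy ynones are less secure than those with enones. Ring B would still be acylated on the diarylmethane, and two benzyl ethers removed.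
- Comparison: it is better for ring A, and equal for ring B. The chosen plan sets against it that the annulation is spent on the ring that is difficult to obtain, that ring A is bought as symmetric 1, and that the Hoesch acylation is self‑limiting on each ring.

**Alternative 3:** Ring A is cut at C1–C2 (bridge‑bearing carbon to hydroxyl carbon) and carried as the 4‑methoxy‑2‑pyranone A7 with a 2‑(ring B aryl)ethyl chain at C6. Methoxide would open the lactone, and the ketone enolate carbon that carries the ring B benzyl group would attack the liberated ester to give resorcinol A8.
- Merits: the pyranone core is a cheap commercial building block that can be extended at its 6‑methyl group. The ring transformation has good precedent, forms only one bond and fixes the ring A methoxy group.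
- Weak points: the closing enolate is not the most acidic one, and oxygen re‑closure only returns A7. Ring B must be complete and correctly differentiated before the key step, which is the real difficulty of the target. Both acetyl groups still come at the end, exactly as in the chosen plan.
- Comparison: the key step is mechanistically close to the second half of the chosen one, its precursor is probably quicker to reach, and it can be studied from an isolable pyranone. The chosen plan sets against it that its annulation forms two bonds and so fixes the C‑methyl, the methoxy group and the bridge of ring B by connectivity, leaving selective functionalisation to the symmetric ring A only.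

Key step: step 6

## Route

Assumption: in 4, 5, 6, 7 and 9 the descriptor (E) at the enol ether double bond means ester and methoxy on opposite sides, so that the ester is cis to the carbon chain; this is the geometry of commercial 4 and the one the ring closure needs.

Step 1
Reactants: 1 5-methoxybenzene-1,3-diol (5-methoxyresorcinol)
Product: 2 1-methoxy-3,5-bis(methoxymethoxy)benzene
Conditions: MOMCl, iPr2NEt, CH2Cl2, 0 °C to rt
Reagents that add atoms: chloromethyl methyl ether, COCCl
Why: O-alkylation of both phenols by the reactive alpha-chloro ether under amine base (Williamson-type acetal formation); the acetal ethers are chosen because they direct the next lithiation and withstand the bases and the hydrogenation that follow.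

Step 2
Reactants: 2 1-methoxy-3,5-bis(methoxymethoxy)benzene
Product: 3 4-methoxy-2,6-bis(methoxymethoxy)benzaldehyde
Conditions: n-BuLi, TMEDA, THF, 0 °C; DMF, 0 °C to rt; aq. NH4Cl
Reagents that add atoms: N,N-dimethylformamide, CN(C)C=O
Why: Directed ortho-metalation followed by formylation of the aryllithium; the C–H between the two chelating acetal oxygens should be lithiated in preference to the two C–H flanked by one acetal and the weaker methoxy director.

Step 3
Reactants: 4 methyl (E)-4-bromo-3-methoxybut-2-enoate
Product: 5 methyl (E)-4-(diethoxyphosphoryl)-3-methoxybut-2-enoate
Conditions: P(OEt)3, neat, 120 °C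
Reagents that add atoms: triethyl phosphite, CCOP(OCC)OCC
Why: Michaelis–Arbuzov reaction of a primary allylic-type bromide; the enol ether double bond is not involved and keeps its (E)-geometry.

Step 4
Reactants: 3 4-methoxy-2,6-bis(methoxymethoxy)benzaldehyde; 5 methyl (E)-4-(diethoxyphosphoryl)-3-methoxybut-2-enoate
Product: 6 methyl (2E,4E)-3-methoxy-5-[4-methoxy-2,6-bis(methoxymethoxy)phenyl]penta-2,4-dienoate
Conditions: NaH, THF, 0 °C; then 3, 0 °C to rt
Reagents that add atoms: none
Why: Horner–Wadsworth–Emmons olefination with the stabilised anion of a vinylogous phosphonoacetate, which reacts at the phosphorus-bearing carbon; the new double bond should be (E), but its geometry is immaterial because it is saturated in the next step.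

Step 5
Reactants: 6 methyl (2E,4E)-3-methoxy-5-[4-methoxy-2,6-bis(methoxymethoxy)phenyl]penta-2,4-dienoate
Product: 7 methyl (E)-3-methoxy-5-[4-methoxy-2,6-bis(methoxymethoxy)phenyl]pent-2-enoate
Conditions: H2 (1 atm), Pd/C, EtOAc, rt
Reagents that add atoms: none
Why: Chemoselective catalytic hydrogenation: the disubstituted styrenyl double bond is reduced, while the trisubstituted donor–acceptor enol ether double bond is inert at ambient pressure, as in the hydrogenation of styryl 4-methoxypyranones at the styryl bond only; the acetal ethers are not hydrogenolysed.

Step 6
Reactants: 7 methyl (E)-3-methoxy-5-[4-methoxy-2,6-bis(methoxymethoxy)phenyl]pent-2-enoate; 8 N-methoxy-N-methylpropanamide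
Product: 10 5-methoxy-4-{[4-methoxy-2,6-bis(methoxymethoxy)phenyl]methyl}-2-methylbenzene-1,3-diol, via keto ester 9 (not isolated)
Conditions: LiN(iPr)2, THF, −78 °C; 8, −78 to −20 °C; then NaOMe, MeOH, 65 °C; aq. NH4Cl
Reagents that add atoms: none
Why: LiN(iPr)2 removes a proton from C4 of 7, the gamma CH2 that the (E)-geometry holds beside the ester carbonyl, and gives the lithium dienolate of a vinylogous carbonate. The dienolate is acylated at its gamma carbon by amide 8 (Claisen-type gamma-acylation of 3-alkoxy-2-enoate dienolates); the lithium-chelated N-methoxy-N-methyl hemiaminal does not collapse in the cold, so no acidic ketone appears while dienolate is still present, and the amide, less acidic than an ester, is not enolised. Methanolic NaOMe then releases keto ester 9 and equilibrates its enolates; the enolate carbon of the ethyl ketone (C6) adds to the ester carbonyl in a 6-exo-trig Claisen (Dieckmann-type) closure, methoxide leaves, and two enolisations give the arene, which is trapped as its phenoxide. The closest known reaction type is the base-induced conversion of 3-methoxy-5-oxo-2-enoates, or of the 4-methoxy-2-pyranones in equilibrium with them, into phloroglucinol monomethyl ethers (the polyketide Claisen mode). No lasting stereocentre is created: C4 of 9 is racemic and becomes an aromatic carbon. Two selectivities are needed, gamma- over alpha-acylation and carbon- over oxygen-cyclisation. The first rests on the 3-methoxy group, which makes the gamma terminus the reactive end of the dienolate; the second rests on reversibility, since a pyranone from oxygen closure is reopened by methoxide whereas phenoxide formation is irreversible. The (E)-enoate keeps the ester and the ketone chain on the same side of the double bond for closure, and the enol ether fixes the methoxy group on the carbon next to the bridge-bearing carbon.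

Step 7
Reactants: 10 5-methoxy-4-{[4-methoxy-2,6-bis(methoxymethoxy)phenyl]methyl}-2-methylbenzene-1,3-diol
Product: 11 4-[(2,6-dihydroxy-4-methoxyphenyl)methyl]-5-methoxy-2-methylbenzene-1,3-diol
Conditions: HCl (2 M), MeOH, 45 °C, under argon
Reagents that add atoms: none
Why: Acid-catalysed acetal exchange (cleavage of aryl methoxymethyl ethers); the large excess of methanol captures the methoxymethyl cation as its dimethyl acetal so that it does not alkylate the electron-rich rings, and dilute acid at moderate temperature should spare the diarylmethane.

Step 8
Reactants: 11 4-[(2,6-dihydroxy-4-methoxyphenyl)methyl]-5-methoxy-2-methylbenzene-1,3-diol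
Product: 12 1-{3-[(3-acetyl-2,6-dihydroxy-4-methoxyphenyl)methyl]-4,6-dihydroxy-2-methoxy-5-methylphenyl}ethan-1-one
Conditions: MeCN, ZnCl2, HCl (g), Et2O, 0 °C; then H2O, 90 °C
Reagents that add atoms: acetonitrile, CC#N; water, O
Why: Twofold Hoesch acylation: the nitrilium electrophile attacks ring B at its only free carbon and ring A at one of its two equivalent free carbons, each ring is switched off by its own ketiminium group after one acylation, and hydrolysis of the two ketiminium chlorides gives the methyl ketones.

## Compound list

1 | 5-methoxybenzene-1,3-diol (5-methoxyresorcinol) | COc1cc(O)cc(O)c1 | starting material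
2 | 1-methoxy-3,5-bis(methoxymethoxy)benzene | COCOc1cc(OC)cc(OCOC)c1 | intermediate
3 | 4-methoxy-2,6-bis(methoxymethoxy)benzaldehyde | COCOc1cc(OC)cc(OCOC)c1C=O | intermediate
4 | methyl (E)-4-bromo-3-methoxybut-2-enoate | COC(=O)/C=C(/OC)CBr | starting material
5 | methyl (E)-4-(diethoxyphosphoryl)-3-methoxybut-2-enoate | COC(=O)/C=C(/OC)CP(=O)(OCC)OCC | intermediate
6 | methyl (2E,4E)-3-methoxy-5-[4-methoxy-2,6-bis(methoxymethoxy)phenyl]penta-2,4-dienoate | COC(=O)/C=C(/OC)\C=C\c1c(OCOC)cc(OC)cc1OCOC | intermediate
7 | methyl (E)-3-methoxy-5-[4-methoxy-2,6-bis(methoxymethoxy)phenyl]pent-2-enoate | COC(=O)/C=C(/OC)CCc1c(OCOC)cc(OC)cc1OCOC | intermediate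
8 | N-methoxy-N-methylpropanamide | CCC(=O)N(C)OC | starting material
9 | methyl (E)-3-methoxy-4-{[4-methoxy-2,6-bis(methoxymethoxy)phenyl]methyl}-5-oxohept-2-enoate (racemic at C4; formed in the flask, not isolated) | COC(=O)/C=C(/OC)C(Cc1c(OCOC)cc(OC)cc1OCOC)C(=O)CC | intermediate
10 | 5-methoxy-4-{[4-methoxy-2,6-bis(methoxymethoxy)phenyl]methyl}-2-methylbenzene-1,3-diol | COc1cc(O)c(C)c(O)c1Cc1c(OCOC)cc(OC)cc1OCOC | intermediate
11 | 4-[(2,6-dihydroxy-4-methoxyphenyl)methyl]-5-methoxy-2-methylbenzene-1,3-diol | COc1cc(O)c(C)c(O)c1Cc1c(O)cc(OC)cc1O | intermediate
12 | 1-{3-[(3-acetyl-2,6-dihydroxy-4-methoxyphenyl)methyl]-4,6-dihydroxy-2-methoxy-5-methylphenyl}ethan-1-one | COc1cc(O)c(Cc2c(O)c(C)c(O)c(C(C)=O)c2OC)c(O)c1C(C)=O | target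

## Step count and least certain steps

Total: 8 steps. Longest linear sequence: 7 steps (steps 1, 2, 4, 5, 6, 7 and 8; step 3 prepares the phosphonate on a side branch).

**Step 6 (key step).** The most likely failures are three.
- Acylation of the dienolate at its alpha carbon or on oxygen, because the gamma carbon of 7 is secondary and carries a bulky arylethyl residue.
- Early collapse of the hemiaminal adduct, which would let the liberated ketone protonate unreacted dienolate and stall conversion.
- In the methoxide stage, closure through oxygen to a pyranone that reopens only slowly, or retro-Claisen loss of the propanoyl group before carbon closure.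

The fallback gives up the annulation and makes the bridge-to-ring B bond by electrophilic substitution. It sets out from 2 and 3 and returns at 10. Aldehyde 3 is reduced with NaBH4 in MeOH to [4-methoxy-2,6-bis(methoxymethoxy)phenyl]methanol F1. In parallel, 2 is lithiated as in step 2 and quenched with MeI to give 5-methoxy-1,3-bis(methoxymethoxy)-2-methylbenzene F2, which dilute HCl in MeOH converts into 5-methoxy-2-methylbenzene-1,3-diol F3. Friedel–Crafts benzylation of an excess of F3 with F1 (catalytic Sc(OTf)3, MeCN, 0 °C) should give 10, because the two open carbons of F3 are equivalent. Partial loss of acetal groups at this point would not matter, since step 7 removes them.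

**Step 8.** Three things may go wrong.
- The mono-ketiminium salt may precipitate from ether before the second ring has reacted, leaving incomplete acylation.
- The strongly acidic medium may cleave or scramble the methylene bridge by protonation at a bridge-bearing ring carbon and loss of a stabilised benzyl cation.
- Ring A may take up a second acyl group if the intermediate stays in solution too long.

The fallback replaces electrophilic acylation by a rearrangement under neutral conditions. It sets out from 11 and returns at 12. Peracetylation (Ac2O, pyridine) gives 2-[(2,4-diacetoxy-6-methoxy-3-methylphenyl)methyl]-5-methoxy-1,3-phenylene diacetate F4. Photo-Fries rearrangement (254 nm, degassed MeCN) can deliver an acyl group only to C5′ in ring B and to the equivalent carbons C3 and C5 in ring A, and a ring that has become an ortho-hydroxy ketone is poorly photoreactive. The two remaining aryl acetates are then removed with dilute HCl in MeOH to give 12.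

**Step 2.** Lithiation may take place in part at a carbon flanked by one acetal ether and the methoxy group, which would give the isomeric aldehyde and finally the wrong substitution pattern in ring A. The fallback fixes the position by halogen–metal exchange instead of proton abstraction. It sets out from 1 and returns at 3. Iodination of 1 (I2, NaHCO3, H2O–THF, 0 °C) should go to the carbon between the two hydroxyls, as with resorcinol itself, giving 2-iodo-5-methoxybenzene-1,3-diol F5. Protection (MOMCl, iPr2NEt) gives 2-iodo-5-methoxy-1,3-bis(methoxymethoxy)benzene F6, and iodine–lithium exchange (n-BuLi, THF, −78 °C) followed by DMF gives 3.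

**Step 5.** Hydrogenation may run on into the enol ether double bond, or add 1,4 across the diene and leave the double bond out of conjugation with the ester. The fallback saturates the chain before the enol ether exists. It sets out from 3 and returns at 7. Claisen–Schmidt condensation of 3 with acetone (NaOH, aqueous acetone) gives (E)-4-[4-methoxy-2,6-bis(methoxymethoxy)phenyl]but-3-en-2-one F7. Hydrogenation (H2, Pd/C) gives 4-[4-methoxy-2,6-bis(methoxymethoxy)phenyl]butan-2-one F8. Carboxylation at the methyl group (NaH, dimethyl carbonate, THF, reflux) gives methyl 5-[4-methoxy-2,6-bis(methoxymethoxy)phenyl]-3-oxopentanoate F9, and O-methylation of its enolate (Me2SO4, K2CO3, DMF) gives the (E)-enol ether 7.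

## Further compounds

F1 | step 6 | [4-methoxy-2,6-bis(methoxymethoxy)phenyl]methanol | COCOc1cc(OC)cc(OCOC)c1CO
F2 | step 6 | 5-methoxy-1,3-bis(methoxymethoxy)-2-methylbenzene | COCOc1cc(OC)cc(OCOC)c1C
F3 | step 6 | 5-methoxy-2-methylbenzene-1,3-diol | COc1cc(O)c(C)c(O)c1
F4 | step 8 | 2-[(2,4-diacetoxy-6-methoxy-3-methylphenyl)methyl]-5-methoxy-1,3-phenylene diacetate | COc1cc(OC(C)=O)c(C)c(OC(C)=O)c1Cc1c(OC(C)=O)cc(OC)cc1OC(C)=O
F5 | step 2 | 2-iodo-5-methoxybenzene-1,3-diol | COc1cc(O)c(I)c(O)c1
F6 | step 2 | 2-iodo-5-methoxy-1,3-bis(methoxymethoxy)benzene | COCOc1cc(OC)cc(OCOC)c1I
F7 | step 5 | (E)-4-[4-methoxy-2,6-bis(methoxymethoxy)phenyl]but-3-en-2-one | CC(=O)/C=C/c1c(OCOC)cc(OC)cc1OCOC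
F8 | step 5 | 4-[4-methoxy-2,6-bis(methoxymethoxy)phenyl]butan-2-one | CC(=O)CCc1c(OCOC)cc(OC)cc1OCOC
F9 | step 5 | methyl 5-[4-methoxy-2,6-bis(methoxymethoxy)phenyl]-3-oxopentanoate | COC(=O)CC(=O)CCc1c(OCOC)cc(OC)cc1OCOC
A1 | alternative 1 | 5-(benzyloxy)-4-{[2,6-bis(benzyloxy)-4-methoxyphenyl]methyl}-3-methoxy-6-methyl-2-(trimethylsilyl)phenyl trifluoromethanesulfonate | COc1c([Si](C)(C)C)c(OS(=O)(=O)C(F)(F)F)c(C)c(OCc2ccccc2)c1Cc1c(OCc2ccccc2)cc(OC)cc1OCc1ccccc1
A2 | alternative 1 | acetic acid | CC(=O)O
A3 | alternative 1 | 1-{3-[(2,6-bis(benzyloxy)-4-methoxyphenyl)methyl]-4-(benzyloxy)-6-hydroxy-2-methoxy-5-methylphenyl}ethan-1-one | COc1c(C(C)=O)c(O)c(C)c(OCc2ccccc2)c1Cc1c(OCc2ccccc2)cc(OC)cc1OCc1ccccc1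
A4 | alternative 2 | 2-{[2,4-bis(benzyloxy)-6-methoxy-3-methylphenyl]methyl}-1-methoxy-1,3-bis(trimethylsilyloxy)buta-1,3-diene | COC(O[Si](C)(C)C)=C(Cc1c(OCc2ccccc2)c(C)c(OCc2ccccc2)cc1OC)C(=C)O[Si](C)(C)C
A5 | alternative 2 | 4-methoxybut-3-yn-2-one | COC#CC(C)=O
A6 | alternative 2 | 1-{3-[(2,4-bis(benzyloxy)-6-methoxy-3-methylphenyl)methyl]-2,4-dihydroxy-6-methoxyphenyl}ethan-1-one | COc1cc(O)c(Cc2c(OCc3ccccc3)c(C)c(OCc3ccccc3)cc2OC)c(O)c1C(C)=O
A7 | alternative 3 | 4-methoxy-6-{2-[6-methoxy-2,4-bis(methoxymethoxy)-3-methylphenyl]ethyl}-2H-pyran-2-one | COc1cc(CCc2c(OCOC)c(C)c(OCOC)cc2OC)oc(=O)c1
A8 | alternative 3 | 5-methoxy-2-{[6-methoxy-2,4-bis(methoxymethoxy)-3-methylphenyl]methyl}benzene-1,3-diol | COc1cc(O)c(Cc2c(OCOC)c(C)c(OCOC)cc2OC)c(O)c1
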